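**Retrosynthetic overview**

- The target is the (2R,3S,4S,5S)-oxolane O1–C2(ring A, 3-hydroxy-4,5-dimethoxyphenyl)–C3(Me)–C4(Me)–C5(ring B, 3,4,5-trimethoxyphenyl). The plan rests on one feature: the C3 methyl stands cis to ring A on C2, against steric preference, in a ring whose aryl groups are 2,5-cis. C3 is therefore carried as an exocyclic C3=CH2 and reduced late from the face turned away from both aryl groups.
- End game: C3–H and the phenol are revealed from a 3-methylene oxolane with ring A protected as its benzyl ether.
- Key disconnection, C3–C4: the only ring (the oxolane) is closed by 5-exo-dig attack of a C4 radical, released from an S-methyl xanthate, on the ethynyl group carried by C2.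
- The open-chain ether is cut at C5–O1: invertive benzylic opening of the (2S,3S)-epoxide of (E)-1-(3,4,5-trimethoxyphenyl)propene by an (R)-1-arylpropargyl alcohol. C2 comes from a catalytic asymmetric alkynylation, C5 from a Shi epoxidation.

Key step: step 9

Remark on numbering: ring atoms are numbered O1, C2 (ring A), C3, C4, C5 (ring B) throughout.

Assumption: (R,R)-ProPhenol is taken as the ligand antipode that sends the alkynyl group to the Re face of the benzyl-protected aldehyde. The sense should be checked by Mosher ester analysis on the first run, and the (S,S)-ligand used with no other change if it proves opposite.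

**Route**

Step 1
Reactants: 1 3-hydroxy-4,5-dimethoxybenzaldehyde
Product: 2 3-(benzyloxy)-4,5-dimethoxybenzaldehyde
Conditions: BnBr, K2CO3, DMF, rt
Reagents that add atoms: benzyl bromide, BrCc1ccccc1
Why: Williamson etherification of the phenoxide (SN2 on benzyl bromide); the benzyl ether should mask the acidic phenol through the organozinc, Lewis acid, hydride base and radical steps and is removed by hydrogenolysis at the end.

Step 2
Reactants: 2 3-(benzyloxy)-4,5-dimethoxybenzaldehyde; 3 trimethylsilylacetylene
Product: 5 (1S)-1-[3-(benzyloxy)-4,5-dimethoxyphenyl]-3-(trimethylsilyl)prop-2-yn-1-ol, via methyl[(trimethylsilyl)ethynyl]zinc 4 (not isolated)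
Conditions: Me2Zn (3 equiv), (R,R)-ProPhenol (10 mol%), Ph3PO (20 mol%), PhMe, 0–4 °C; aq. NH4Cl
Reagents that add atoms: none
Why: Trost dinuclear zinc–ProPhenol asymmetric alkynylation of an aromatic aldehyde, in which alkynylzinc 4 (from 3 and Me2Zn) adds to the Re face of the aldehyde held in the chiral dinuclear pocket, setting the future C2 as the (S)-silylated carbinol (the descriptor becomes R once the silyl group is removed).

Step 3
Reactants: 5 (1S)-silylated propargylic alcohol
Product: 6 (1R)-1-[3-(benzyloxy)-4,5-dimethoxyphenyl]prop-2-yn-1-ol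
Conditions: K2CO3 (0.2 equiv), MeOH, rt
Reagents that add atoms: none
Why: Methoxide-catalysed protodesilylation of the alkynyl C–Si bond; the carbinol centre is not involved and the benzyl ether is stable, so the configuration is kept (the change from S to R is only a change of CIP priority).

Step 4
Reactants: 7 3,4,5-trimethoxybenzaldehyde
Product: 8 rac-1-(3,4,5-trimethoxyphenyl)propan-1-ol
Conditions: EtMgBr, THF, 0 °C to rt; aq. NH4Cl
Reagents that add atoms: ethylmagnesium bromide, CC[Mg]Br
Why: Grignard 1,2-addition to an aromatic aldehyde; the racemic carbinol is acceptable because this centre is removed in step 5.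

Step 5
Reactants: 8 rac-1-(3,4,5-trimethoxyphenyl)propan-1-ol
Product: 9 1,2,3-trimethoxy-5-[(1E)-prop-1-en-1-yl]benzene
Conditions: TsOH·H2O (2 mol%), PhMe, reflux, Dean–Stark, short reaction time
Reagents that add atoms: none
Why: Acid-catalysed E1 dehydration through the benzylic cation, which should give the conjugated E alkene as the thermodynamic product; low acid loading and dilution are used to hold back dimerisation of the styrene.

Step 6
Reactants: 9 (E)-alkene
Product: 10 (2S,3S)-2-methyl-3-(3,4,5-trimethoxyphenyl)oxirane
Conditions: L-fructose-derived Shi ketone (ent-Shi ketone, 30 mol%), KHSO5 (as 2KHSO5·KHSO4·K2SO4), K2CO3, Bu4NHSO4, MeCN–CH2(OMe)2, aq. Na2B4O7 buffer (pH 10.5), 0 °C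
Reagents that add atoms: potassium peroxymonosulfate, [K+].[O-]S(=O)(=O)OO
Why: Shi asymmetric epoxidation, in which the chiral dioxirane formed in the flask from the ketone and KHSO5 transfers oxygen through a spiro transition state and sets both epoxide carbons; the D-fructose-derived ketone is known to give (R,R)-epoxides from (E)-β-methylstyrenes, so its enantiomer is used to reach (2S,3S), and the basic buffer protects the acid-sensitive aryl epoxide.

Step 7
Reactants: 6 (1R)-propargylic alcohol; 10 (2S,3S)-epoxide
Product: 11 (1R,2S)-1-({(1R)-1-[3-(benzyloxy)-4,5-dimethoxyphenyl]prop-2-yn-1-yl}oxy)-1-(3,4,5-trimethoxyphenyl)propan-2-ol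
Conditions: 6 (2 equiv, excess recovered), 10 added slowly, BF3·OEt2 (10 mol%), 4 Å MS, CH2Cl2, −78 to −40 °C; Et3N quench
Reagents that add atoms: none
Why: Lewis acid-catalysed alcoholysis of an aryl epoxide, in which BF3 polarises the benzylic C–O bond and the alcohol attacks that carbon from the rear, so the future C5 is inverted (3S in the epoxide, 1R in the ether) while the carbinol carbon and the propargylic centre of 6 keep their configuration; any minor enantiomer of 6 or 10 ends up in a diastereomeric ether that chromatography should remove here.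

Step 8
Reactants: 11 hydroxy ether
Product: 13 O-[(1R,2S)-1-({(1R)-1-[3-(benzyloxy)-4,5-dimethoxyphenyl]prop-2-yn-1-yl}oxy)-1-(3,4,5-trimethoxyphenyl)propan-2-yl] S-methyl carbonodithioate, via sodium xanthate 12 (not isolated)
Conditions: NaH (1.1 equiv), imidazole (cat.), THF, 0 °C; CS2; then MeI, 0 °C to rt
Reagents that add atoms: carbon disulfide, S=C=S; iodomethane, CI
Why: Standard xanthate formation, in which the sodium alkoxide adds to CS2 and the dithiocarbonate salt 12 is S-methylated; with only a slight excess of base the more acidic hydroxyl is deprotonated ahead of the terminal alkyne, and no stereocentre is touched.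

Step 9
Reactants: 13 xanthate
Product: 14 (2R,4S,5S)-2-[3-(benzyloxy)-4,5-dimethoxyphenyl]-4-methyl-3-methylidene-5-(3,4,5-trimethoxyphenyl)oxolane
Conditions: Bu3SnH (1.3 equiv) and AIBN (0.2 equiv) added by syringe pump over 4 h to 13 (0.01 M), PhMe, 90 °C; aq. KF work-up
Reagents that add atoms: none
Why: Bu3Sn• adds to the thiocarbonyl sulfur of 13 and β-scission releases the secondary C4 radical, which attacks the internal carbon of the ethynyl group to form C3–C4; the vinyl radical then takes hydrogen from Bu3SnH and leaves the exocyclic C3=CH2. The closest known reaction type is the tin hydride-mediated 5-exo-dig cyclisation of β-alkoxyalkyl radicals from propargyl ethers to 3-methylenetetrahydrofurans, started here by Barton–McCombie-type radical generation. The oxolane ring (O1, C2–C5) closes in the 5-exo-dig mode, which should be favoured over 6-endo by the short C–O bonds of the 3-oxa tether and the linear alkyne. The only new stereocentre, C4, is set under substrate control: the radical is planar, so the xanthate configuration does not matter, and in the chair-like (Beckwith–Houk) transition state with ring A and ring B both pseudo-equatorial, which the fixed 2,5-cis relationship allows, the C4 methyl turns away from ring B on C5 and should end trans to it. The step needs 4,5-trans selectivity and ring closure before reduction of the open-chain radical; the first is secured by the aryl-bearing C5 next to the radical centre, the second by the low stannane concentration (slow addition, high dilution) and the rate gain from the ether oxygen in the tether.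

Step 10
Reactants: 14 3-methylidene oxolane
Product: 15 (2R,3S,4S,5S)-2-[3-(benzyloxy)-4,5-dimethoxyphenyl]-3,4-dimethyl-5-(3,4,5-trimethoxyphenyl)oxolane
Conditions: H2 (1 atm), PtO2 (5 mol%), EtOAc, rt
Reagents that add atoms: none
Why: Heterogeneous syn-hydrogenation of a 1,1-disubstituted exocyclic alkene, in which the catalyst surface should reach C3=CH2 from the face opposite ring A on C2 and ring B on C5 (the face carrying only the C4 methyl), so the new C3 methyl is pushed to the aryl face and C3 is set as S, cis to ring A and trans to the C4 methyl; platinum is chosen over palladium because it migrates double bonds and cleaves benzylic C–O bonds far less readily.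

Step 11
Reactants: 15 benzyl-protected oxolane
Product: 16 5-[(2R,3S,4S,5S)-3,4-dimethyl-5-(3,4,5-trimethoxyphenyl)oxolan-2-yl]-2,3-dimethoxyphenol (CNP0293669.2)
Conditions: H2 (1 atm), 10% Pd/C, EtOAc–EtOH, rt, stopped at full conversion
Reagents that add atoms: none
Why: Hydrogenolysis of the aryl benzyl ether, which should be much faster than cleavage of the hindered secondary benzylic C–O bonds of the oxolane, so the phenol is freed with all four stereocentres untouched.

**Compound list**

1 | 3-hydroxy-4,5-dimethoxybenzaldehyde | COc1cc(C=O)cc(O)c1OC | starting material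
2 | 3-(benzyloxy)-4,5-dimethoxybenzaldehyde | COc1cc(C=O)cc(OCc2ccccc2)c1OC | intermediate
3 | trimethylsilylacetylene | C#C[Si](C)(C)C | starting material
4 | methyl[(trimethylsilyl)ethynyl]zinc | C[Zn]C#C[Si](C)(C)C | intermediate
5 | (1S)-1-[3-(benzyloxy)-4,5-dimethoxyphenyl]-3-(trimethylsilyl)prop-2-yn-1-ol | COc1cc([C@@H](C#C[Si](C)(C)C)O)cc(OCc2ccccc2)c1OC | intermediate
6 | (1R)-1-[3-(benzyloxy)-4,5-dimethoxyphenyl]prop-2-yn-1-ol | COc1cc([C@@H](C#C)O)cc(OCc2ccccc2)c1OC | intermediate
7 | 3,4,5-trimethoxybenzaldehyde | COc1cc(C=O)cc(OC)c1OC | starting material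
8 | rac-1-(3,4,5-trimethoxyphenyl)propan-1-ol | CCC(O)c1cc(OC)c(OC)c(OC)c1 | intermediate
9 | 1,2,3-trimethoxy-5-[(1E)-prop-1-en-1-yl]benzene | C/C=C/c1cc(OC)c(OC)c(OC)c1 | intermediate
10 | (2S,3S)-2-methyl-3-(3,4,5-trimethoxyphenyl)oxirane | C[C@@H]1O[C@H]1c1cc(OC)c(OC)c(OC)c1 | intermediate
11 | (1R,2S)-1-({(1R)-1-[3-(benzyloxy)-4,5-dimethoxyphenyl]prop-2-yn-1-yl}oxy)-1-(3,4,5-trimethoxyphenyl)propan-2-ol | COc1cc([C@@H](C#C)O[C@H](c2cc(OC)c(OC)c(OC)c2)[C@H](C)O)cc(OCc2ccccc2)c1OC | intermediate
12 | sodium O-[(1R,2S)-1-({(1R)-1-[3-(benzyloxy)-4,5-dimethoxyphenyl]prop-2-yn-1-yl}oxy)-1-(3,4,5-trimethoxyphenyl)propan-2-yl] carbonodithioate | COc1cc([C@@H](C#C)O[C@H](c2cc(OC)c(OC)c(OC)c2)[C@H](C)OC(=S)[S-])cc(OCc2ccccc2)c1OC.[Na+] | intermediate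
13 | O-[(1R,2S)-1-({(1R)-1-[3-(benzyloxy)-4,5-dimethoxyphenyl]prop-2-yn-1-yl}oxy)-1-(3,4,5-trimethoxyphenyl)propan-2-yl] S-methyl carbonodithioate | COc1cc([C@@H](C#C)O[C@H](c2cc(OC)c(OC)c(OC)c2)[C@H](C)OC(=S)SC)cc(OCc2ccccc2)c1OC | intermediate
14 | (2R,4S,5S)-2-[3-(benzyloxy)-4,5-dimethoxyphenyl]-4-methyl-3-methylidene-5-(3,4,5-trimethoxyphenyl)oxolane | COc1cc([C@@H]2O[C@H](c3cc(OC)c(OC)c(OC)c3)[C@@H](C)C2=C)cc(OCc3ccccc3)c1OC | intermediate
15 | (2R,3S,4S,5S)-2-[3-(benzyloxy)-4,5-dimethoxyphenyl]-3,4-dimethyl-5-(3,4,5-trimethoxyphenyl)oxolane | COc1cc([C@@H]2O[C@H](c3cc(OC)c(OC)c(OC)c3)[C@@H](C)[C@@H]2C)cc(OCc3ccccc3)c1OC | intermediate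
16 | 5-[(2R,3S,4S,5S)-3,4-dimethyl-5-(3,4,5-trimethoxyphenyl)oxolan-2-yl]-2,3-dimethoxyphenol | COc1cc([C@@H]2O[C@H](c3cc(OC)c(OC)c(OC)c3)[C@@H](C)[C@@H]2C)cc(O)c1OC | target

**Step count**

Total steps: 11. Longest linear sequence: 8 steps (steps 1, 2, 3, 7, 8, 9, 10, 11; the ring B branch through steps 4, 5, 6 is equally long).

**Steps most likely to fail**

Step 9 (key step). Hydrogen may be transferred from the stannane to the open-chain C4 radical before the ring closes, facial discrimination at C4 may be weak at 90 °C, or the xanthate may undergo thermal syn-elimination. The fallback is an iodine atom-transfer cyclisation, which has no hydride present during ring closure and runs at or below room temperature. It sets out from hydroxy ether 11. Appel-type iodination (I2, PPh3, imidazole, PhMe, 60 °C) should give, with inversion, the secondary iodide 1-(benzyloxy)-5-[(1R)-1-{[(1R,2R)-2-iodo-1-(3,4,5-trimethoxyphenyl)propyl]oxy}prop-2-yn-1-yl]-2,3-dimethoxybenzene F2. Et3B with a trace of air in benzene at 0 °C to rt then carries a chain in which the same C4 radical closes 5-exo-dig and the vinyl radical takes iodine from F2. This should give the vinyl iodide (2S,4S,5S)-2-[3-(benzyloxy)-4,5-dimethoxyphenyl]-3-(iodomethylidene)-4-methyl-5-(3,4,5-trimethoxyphenyl)oxolane F3 as an E/Z mixture; its spatial arrangement is that of 14, and the C2 descriptor changes only through the priority of iodine. Radical hydrodeiodination of F3 (Bu3SnH, AIBN, PhH, 80 °C) comes back to the route at 14.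

Step 7. The activated epoxide may ionise fully to a benzylic cation, which would erode the inversion at C5 or divert material by 1,2-hydride shift to the aryl ketone, and capture by the hindered secondary alcohol may be slow. The fallback sets out from propargylic alcohol 6 and alkene 9 and gives up reagent control at C5 in exchange for a very dependable ether formation. Bromoetherification (NBS, CH2Cl2, −20 °C, 9 in excess) should add bromine and the alkoxy group anti across the E double bond, with the ether oxygen at the benzylic carbon. The addition is not face-selective, so two diastereomers differing at C5 are expected and are separated by chromatography. The isomer with the required C5 configuration is 1-(benzyloxy)-5-[(1R)-1-{[(1R,2S)-2-bromo-1-(3,4,5-trimethoxyphenyl)propyl]oxy}prop-2-yn-1-yl]-2,3-dimethoxybenzene F1. Under the conditions of step 9 (Bu3SnH, AIBN, PhMe, 90 °C) F1 should give the same C4 radical and comes back to the route at 14, so that steps 6, 7 and 8 are bypassed.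

Step 10. Hydrogen may be delivered in part to the aryl-bearing face, or the catalyst may move the double bond into the ring (C3=C4), which would erase C4. The fallback is an ionic hydrogenation that sets C3 by a cationic pathway instead of by surface approach. It sets out from 14 with CF3CO2H and Et3SiH in CH2Cl2 at −20 to 0 °C. Protonation of the methylene group should be followed by a suprafacial 1,2-hydride shift from C2 to C3, which places the C3 methyl trans to the C4 methyl and leaves a 2-aryl oxocarbenium ion. The silane then delivers hydride to C2 anti to the C3 methyl, restoring ring A cis to it. This comes back to the route directly at 15 with no new intermediate; the acid contact time must be kept short because the benzylic ring C–O bonds can ionise.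

**Further compounds**

F1 | step 7 | 1-(benzyloxy)-5-[(1R)-1-{[(1R,2S)-2-bromo-1-(3,4,5-trimethoxyphenyl)propyl]oxy}prop-2-yn-1-yl]-2,3-dimethoxybenzene | COc1cc([C@@H](C#C)O[C@H](c2cc(OC)c(OC)c(OC)c2)[C@H](C)Br)cc(OCc2ccccc2)c1OC
F2 | step 9 | 1-(benzyloxy)-5-[(1R)-1-{[(1R,2R)-2-iodo-1-(3,4,5-trimethoxyphenyl)propyl]oxy}prop-2-yn-1-yl]-2,3-dimethoxybenzene | COc1cc([C@@H](C#C)O[C@H](c2cc(OC)c(OC)c(OC)c2)[C@@H](C)I)cc(OCc2ccccc2)c1OC
F3 | step 9 | (2S,4S,5S)-2-[3-(benzyloxy)-4,5-dimethoxyphenyl]-3-(iodomethylidene)-4-methyl-5-(3,4,5-trimethoxyphenyl)oxolane (E/Z mixture) | COc1cc([C@@H]2O[C@H](c3cc(OC)c(OC)c(OC)c3)[C@@H](C)C2=CI)cc(OCc3ccccc3)c1OC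
F0 | step 10 | none | none
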